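**Strategy.** Everything rests on opening ring D at the C-3–O-2 lactone bond and reading C-1 (lactol carbon) and C-3 (lactone carbonyl), the two adjacent carbons on the phenolic ring B, as an ortho-dialdehyde. One carbene-catalysed oxidation then converts the formyl group beside the C-4 phenol into an acyl azolium, adds acetic acid to the other formyl group and closes ring D, which fixes C-1 as a configurationally stable acetoxy acylal. The precursor is the complete depsidone (rings A, B and C) with a free phenol and two neighbouring formyl groups on ring B, assembled by Ullmann etherification of two benzoate-derived rings and lactonization.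

Key step: step 12

Numbering: target and 18 as isobenzofuro[4,5-b][1,4]benzodioxepine (C-1 lactol carbon, C-3 lactone carbonyl, C-4 phenol); 14 as dibenzo[b,e][1,4]dioxepine (formyl groups at C-6 and C-7, phenol at C-8, ring A methyl at C-4 beside the ether bridge).

Assumption: the C-1 lactol of the target can epimerize through its ring-opened formyl acid, so the (R) configuration is taken to hold only in dry, neutral, aprotic medium and acetate 18 is the stable storage form. The sense of induction of the catalyst in step 12 is to be confirmed on the first run, both antipodes of the salt being commercial.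

**Step 1**
Reactants: 1 atraric acid (methyl 2,4-dihydroxy-3,6-dimethylbenzoate)
Product: 2 methyl 2-hydroxy-4-methoxy-3,6-dimethylbenzoate
Conditions: MeI (1.1 equiv), K2CO3, acetone, reflux
Reagents that add atoms: iodomethane, CI
Why: Williamson O-methylation should select the 4-hydroxyl, because the 2-hydroxyl is hydrogen-bonded to the ester carbonyl and flanked by two substituents.

**Step 2**
Reactants: 3 methyl 3,5-dihydroxy-4-methylbenzoate; 4 benzyl bromide
Product: 5 methyl 3,5-bis(benzyloxy)-4-methylbenzoate
Conditions: BnBr (2.4 equiv), K2CO3, DMF, 60 °C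
Reagents that add atoms: benzyl bromide (compound 4), BrCc1ccccc1
Why: Twofold Williamson etherification of the two equivalent phenols gives ethers that tolerate the later acid chloride, hydride, oxidant and hot base and can be removed without hydrogenation.

**Step 3**
Reactants: 5 methyl 3,5-bis(benzyloxy)-4-methylbenzoate
Product: 6 methyl 3,5-bis(benzyloxy)-2-formyl-4-methylbenzoate
Conditions: POCl3, DMF, 0 → 80 °C; then aq. NaOAc
Reagents that add atoms: N,N-dimethylformamide, CN(C)C=O; water, O
Why: Vilsmeier–Haack formylation can only attack the two equivalent free positions, each ortho to one benzyloxy group and para to the other, and so places the carbon that becomes C-3 next to the future phenol.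

**Step 4**
Reactants: 6 methyl 3,5-bis(benzyloxy)-2-formyl-4-methylbenzoate
Product: 7 methyl 3,5-bis(benzyloxy)-2-bromo-6-formyl-4-methylbenzoate
Conditions: NBS, MeCN, 40 °C, dark
Reagents that add atoms: N-bromosuccinimide, O=C1CCC(=O)N1Br
Why: Electrophilic aromatic bromination takes the single remaining ring position, activated ortho and para by the two ether oxygens, which puts the halogen beside the ester carbon that becomes C-1.

**Step 5**
Reactants: 7 methyl 3,5-bis(benzyloxy)-2-bromo-6-formyl-4-methylbenzoate
Product: 8 methyl 3,5-bis(benzyloxy)-2-bromo-6-(1,3-dioxolan-2-yl)-4-methylbenzoate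
Conditions: HOCH2CH2OH, TsOH·H2O (cat.), toluene, reflux, azeotropic removal of water
Reagents that add atoms: ethylene glycol, OCCO
Why: Acid-catalysed acetalization masks the formyl group so that the neighbouring ester can be brought to the aldehyde level on its own.

**Step 6**
Reactants: 8 methyl 3,5-bis(benzyloxy)-2-bromo-6-(1,3-dioxolan-2-yl)-4-methylbenzoate
Product: 9 [3,5-bis(benzyloxy)-2-bromo-6-(1,3-dioxolan-2-yl)-4-methylphenyl]methanol
Conditions: LiAlH4, THF, 0 °C → rt
Reagents that add atoms: none
Why: Hydride reduction of the hindered methyl ester to the benzylic alcohol should leave the acetal, the benzyl ethers and, at this temperature, the aryl bromide untouched.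

**Step 7**
Reactants: 9 [3,5-bis(benzyloxy)-2-bromo-6-(1,3-dioxolan-2-yl)-4-methylphenyl]methanol
Product: 10 3,5-bis(benzyloxy)-2-bromo-6-(1,3-dioxolan-2-yl)-4-methylbenzaldehyde
Conditions: DMP, NaHCO3, CH2Cl2, rt
Reagents that add atoms: none
Why: Buffered Dess–Martin oxidation stops at the aldehyde and keeps the medium non-acidic, so the dioxolane should neither hydrolyse nor migrate to the new formyl group.

**Step 8**
Reactants: 2 methyl 2-hydroxy-4-methoxy-3,6-dimethylbenzoate; 10 3,5-bis(benzyloxy)-2-bromo-6-(1,3-dioxolan-2-yl)-4-methylbenzaldehyde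
Product: 11 methyl 2-[2,4-bis(benzyloxy)-5-(1,3-dioxolan-2-yl)-6-formyl-3-methylphenoxy]-4-methoxy-3,6-dimethylbenzoate
Conditions: CuI (20 mol %), picolinic acid (40 mol %), K3PO4, DMSO, 90 °C
Reagents that add atoms: none
Why: Ullmann-type copper-catalysed diaryl ether synthesis is assisted by the free formyl group ortho to bromine, which lowers the electron density at that carbon and can bind copper, while the acetal, the benzyl ethers and the hindered ester tolerate the phosphate base.

**Step 9**
Reactants: 11 methyl 2-[2,4-bis(benzyloxy)-5-(1,3-dioxolan-2-yl)-6-formyl-3-methylphenoxy]-4-methoxy-3,6-dimethylbenzoate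
Product: 12 2-[2,4-bis(benzyloxy)-5-(1,3-dioxolan-2-yl)-6-formyl-3-methylphenoxy]-4-methoxy-3,6-dimethylbenzoic acid
Conditions: LiI, pyridine, reflux; then cold 0.5 M HCl to pH 4
Reagents that add atoms: none
Why: Iodide cleaves the doubly ortho-substituted methyl ester by SN2 attack at the methyl carbon, a path that ignores the shielding of the carbonyl and spares the aldehyde, the acetal and the aryl ethers.

**Step 10**
Reactants: 12 2-[2,4-bis(benzyloxy)-5-(1,3-dioxolan-2-yl)-6-formyl-3-methylphenoxy]-4-methoxy-3,6-dimethylbenzoic acid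
Product: 13 2-(2,3-diformyl-4,6-dihydroxy-5-methylphenoxy)-4-methoxy-3,6-dimethylbenzoic acid
Conditions: BCl3, C6HMe5, CH2Cl2, −78 → 0 °C; then 1 M HCl–THF, rt
Reagents that add atoms: water, O
Why: Lewis acid cleavage of both aryl benzyl ethers, with pentamethylbenzene trapping the benzyl cation away from the electron-rich C–H position of ring A, also opens the dioxolane (hydrolysis finished in the acidic work-up), while the non-chelated methyl ether of ring A should survive at this temperature.

**Step 11**
Reactants: 13 2-(2,3-diformyl-4,6-dihydroxy-5-methylphenoxy)-4-methoxy-3,6-dimethylbenzoic acid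
Product: 14 8-hydroxy-3-methoxy-1,4,9-trimethyl-11-oxo-11H-dibenzo[b,e][1,4]dioxepine-6,7-dicarbaldehyde
Conditions: (CF3CO)2O (3 equiv), toluene (3 mM), rt; then aq. NaHCO3 work-up
Reagents that add atoms: none
Why: In this mixed-anhydride esterification the hindered, electron-rich acid ionizes to an aroylium ion that is captured by the only hydroxyl able to reach it, the one ortho to the ether oxygen, closing the seven-membered ring C; the other phenol is para to the bridge and hydrogen-bonded to its formyl neighbour.

**Step 12**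
Reactants: 14 8-hydroxy-3-methoxy-1,4,9-trimethyl-11-oxo-11H-dibenzo[b,e][1,4]dioxepine-6,7-dicarbaldehyde; 15 acetic acid
Product: 18 (1R)-4-hydroxy-10-methoxy-5,8,11-trimethyl-3,7-dioxo-1,3-dihydro-7H-isobenzofuro[4,5-b][1,4]benzodioxepin-1-yl acetate, via acyl azolium 16 (not isolated), via hemiacylal acyl azolium 17 (not isolated)
Conditions: cis-2-mesityl-5a,10b-dihydro-4H,6H-indeno[2,1-b][1,2,4]triazolo[4,3-d][1,4]oxazin-2-ium tetrafluoroborate (20 mol %, one antipode, chosen to deliver the (1R) product), 3,3',5,5'-tetra-tert-butyldiphenoquinone (1.2 equiv), AcOH (3 equiv), i-Pr2NEt (0.5 equiv), CHCl3, rt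
Reagents that add atoms: acetic acid (compound 15), CC(=O)O
Why: The carbene adds to the C-7 formyl group, whose oxygen is hydrogen-bonded to the C-8 phenol, and the diphenoquinone oxidizes the adduct by two electrons to acyl azolium 16, while acetic acid adds reversibly to the C-6 formyl group to give the fast-epimerizing hemiacylal 17, whose hydroxyl then attacks the acyl azolium carbon and releases the carbene. The closest known reaction type is the carbene-catalysed oxidative coupling of carboxylic acids with ortho-phthalaldehydes to enantioenriched phthalidyl esters, applied here to an unsymmetrical dialdehyde. Ring D closes by 5-exo-trig acyl substitution at the acyl azolium carbon. The new stereocentre is set under catalyst control in a dynamic kinetic resolution, the aminoindanol backbone of the acyl azolium letting one hemiacylal enantiomer cyclize faster than the other, which re-equilibrates through the free aldehyde, and the acetoxy group then locks the centre as (R). The step needs site selectivity between two unlike formyl groups, and the substrate should secure it because the C-7 formyl group is the less hindered one and is activated by the phenol hydrogen bond, which the acetic acid–acetate buffer keeps from becoming a deactivating phenoxide, whereas the C-6 formyl group is shielded by the ether bridge and the C-4 methyl group of ring A yet is electron-poor enough to take up the small acid. The ring C aryl ester, the phenol and the methyl ether are inert to the mild oxidant.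

**Step 13**
Reactants: 18 (1R)-4-hydroxy-10-methoxy-5,8,11-trimethyl-3,7-dioxo-1,3-dihydro-7H-isobenzofuro[4,5-b][1,4]benzodioxepin-1-yl acetate
Product: 19 (1R)-1,4-dihydroxy-10-methoxy-5,8,11-trimethyl-1H-isobenzofuro[4,5-b][1,4]benzodioxepine-3,7-dione
Conditions: immobilized Candida antarctica lipase B, n-BuOH (5 equiv), MTBE, 25 °C
Reagents that add atoms: none
Why: Lipase-catalysed alcoholysis attacks the acetyl carbonyl and breaks the acyl C–O bond, so the C-1–O bond and the (R) configuration are not touched, and the dry neutral medium limits ring opening of the liberated lactol.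

**Compound list**

1 | atraric acid (methyl 2,4-dihydroxy-3,6-dimethylbenzoate) | COC(=O)c1c(C)cc(O)c(C)c1O | starting material
2 | methyl 2-hydroxy-4-methoxy-3,6-dimethylbenzoate | COC(=O)c1c(C)cc(OC)c(C)c1O | intermediate
3 | methyl 3,5-dihydroxy-4-methylbenzoate | COC(=O)c1cc(O)c(C)c(O)c1 | starting material
4 | benzyl bromide | BrCc1ccccc1 | starting material
5 | methyl 3,5-bis(benzyloxy)-4-methylbenzoate | COC(=O)c1cc(OCc2ccccc2)c(C)c(OCc2ccccc2)c1 | intermediate
6 | methyl 3,5-bis(benzyloxy)-2-formyl-4-methylbenzoate | COC(=O)c1cc(OCc2ccccc2)c(C)c(OCc2ccccc2)c1C=O | intermediate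
7 | methyl 3,5-bis(benzyloxy)-2-bromo-6-formyl-4-methylbenzoate | COC(=O)c1c(Br)c(OCc2ccccc2)c(C)c(OCc2ccccc2)c1C=O | intermediate
8 | methyl 3,5-bis(benzyloxy)-2-bromo-6-(1,3-dioxolan-2-yl)-4-methylbenzoate | COC(=O)c1c(Br)c(OCc2ccccc2)c(C)c(OCc2ccccc2)c1C1OCCO1 | intermediate
9 | [3,5-bis(benzyloxy)-2-bromo-6-(1,3-dioxolan-2-yl)-4-methylphenyl]methanol | OCc1c(Br)c(OCc2ccccc2)c(C)c(OCc2ccccc2)c1C1OCCO1 | intermediate
10 | 3,5-bis(benzyloxy)-2-bromo-6-(1,3-dioxolan-2-yl)-4-methylbenzaldehyde | O=Cc1c(Br)c(OCc2ccccc2)c(C)c(OCc2ccccc2)c1C1OCCO1 | intermediate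
11 | methyl 2-[2,4-bis(benzyloxy)-5-(1,3-dioxolan-2-yl)-6-formyl-3-methylphenoxy]-4-methoxy-3,6-dimethylbenzoate | COC(=O)c1c(C)cc(OC)c(C)c1Oc1c(OCc2ccccc2)c(C)c(OCc2ccccc2)c(C2OCCO2)c1C=O | intermediate
12 | 2-[2,4-bis(benzyloxy)-5-(1,3-dioxolan-2-yl)-6-formyl-3-methylphenoxy]-4-methoxy-3,6-dimethylbenzoic acid | OC(=O)c1c(C)cc(OC)c(C)c1Oc1c(OCc2ccccc2)c(C)c(OCc2ccccc2)c(C2OCCO2)c1C=O | intermediate
13 | 2-(2,3-diformyl-4,6-dihydroxy-5-methylphenoxy)-4-methoxy-3,6-dimethylbenzoic acid | OC(=O)c1c(C)cc(OC)c(C)c1Oc1c(O)c(C)c(O)c(C=O)c1C=O | intermediate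
14 | 8-hydroxy-3-methoxy-1,4,9-trimethyl-11-oxo-11H-dibenzo[b,e][1,4]dioxepine-6,7-dicarbaldehyde (depsidone ortho-dialdehyde) | COc1cc(C)c2C(=O)Oc3c(C)c(O)c(C=O)c(C=O)c3Oc2c1C | intermediate
15 | acetic acid | CC(=O)O | starting material
16 | acyl azolium: C-7 acyl derivative of 14 on the carbene carbon of the cis-fused triazolium, C-6 formyl group free (cation; catalyst drawn without its configuration here and in 17) | Cc1cc(C)c(c(C)c1)-[n+]1c(C(=O)c5c(O)c(C)c6OC(=O)c7c(C)cc(OC)c(C)c7Oc6c5C=O)n2C3c4ccccc4CC3OCc2n1 | intermediate (not isolated)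
17 | hemiacylal acyl azolium: acetic acid adduct of 16 at the C-6 formyl group, both epimers at the hemiacylal carbon in equilibrium (cation) | Cc1cc(C)c(c(C)c1)-[n+]1c(C(=O)c5c(O)c(C)c6OC(=O)c7c(C)cc(OC)c(C)c7Oc6c5C(O)OC(C)=O)n2C3c4ccccc4CC3OCc2n1 | intermediate (not isolated)
18 | (1R)-4-hydroxy-10-methoxy-5,8,11-trimethyl-3,7-dioxo-1,3-dihydro-7H-isobenzofuro[4,5-b][1,4]benzodioxepin-1-yl acetate | COc1cc(C)c2c(c1C)Oc1c(c(C)c(O)c3c1[C@H](OC(C)=O)OC3=O)OC2=O | intermediate
19 | (1R)-1,4-dihydroxy-10-methoxy-5,8,11-trimethyl-1H-isobenzofuro[4,5-b][1,4]benzodioxepine-3,7-dione | COc1cc(C)c2c(c1C)Oc1c(c(C)c(O)c3c1[C@H](O)OC3=O)OC2=O | target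

**Totals.** Total step count: 13. Longest linear sequence: 12 steps (steps 2 to 13, from compound 3).

**Steps most likely to fail**

1. Step 12. The carbene may engage the C-6 formyl group instead of, or alongside, the C-7 formyl group, which would give the isomeric phthalide, or it may discriminate poorly between the hemiacylal enantiomers. The fallback sets out from 14 and comes back at 18. Compound 14 is heated with ethylene glycol (1.2 equiv) and pyridinium p-toluenesulfonate in toluene with azeotropic removal of water under equilibrating conditions. The chelated C-7 formyl group resists acetalization and is the thermodynamically preferred free carbonyl, so the product should be 6-(1,3-dioxolan-2-yl)-8-hydroxy-3-methoxy-1,4,9-trimethyl-11-oxo-11H-dibenzo[b,e][1,4]dioxepine-7-carbaldehyde F1. Pinnick oxidation (NaClO2, NaH2PO4, 2-methyl-2-butene, t-BuOH–H2O) then gives the corresponding 7-carboxylic acid F2. Treatment with 1 M HCl–THF unmasks C-6, and the formyl acid closes to the racemic lactol F3. Lipase-mediated acetylation with vinyl acetate in MTBE, with the lactol racemizing through its open form (dynamic kinetic resolution), should then deliver 18, from which step 13 follows.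

2. Step 8. Carbon–oxygen bond formation may be too slow at a bromide flanked by two substituents, with a weakly nucleophilic chelated phenol, so that protodebromination or decay of the aldehyde takes over on prolonged heating. The fallback sets out from 7 and comes back at 13. Reduction of 7 with NaBH4 in MeOH–THF and acidic work-up gives, by lactonization, 4,6-bis(benzyloxy)-7-bromo-5-methyl-2-benzofuran-1(3H)-one F4, in which the activating carbonyl is tied back in the ring plane and the position next to bromine is less crowded. Copper-catalysed etherification with 2 under the conditions of step 8 should give methyl 2-{[5,7-bis(benzyloxy)-6-methyl-3-oxo-1,3-dihydro-2-benzofuran-4-yl]oxy}-4-methoxy-3,6-dimethylbenzoate F5. LiBH4 in THF reduces the lactone but should spare the doubly ortho-substituted methyl benzoate of ring A, giving methyl 2-[2,4-bis(benzyloxy)-5,6-bis(hydroxymethyl)-3-methylphenoxy]-4-methoxy-3,6-dimethylbenzoate F6. Swern oxidation gives methyl 2-[2,4-bis(benzyloxy)-5,6-diformyl-3-methylphenoxy]-4-methoxy-3,6-dimethylbenzoate F7. LiI in pyridine then gives 2-[2,4-bis(benzyloxy)-5,6-diformyl-3-methylphenoxy]-4-methoxy-3,6-dimethylbenzoic acid F8, and BCl3 with pentamethylbenzene removes both benzyl groups to reach 13.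

3. Step 13. The bulky acylal may turn over slowly in the enzyme pocket or be the mismatched enantiomer for the lipase, and the liberated lactol may epimerize in the time this costs. The fallback sets out from 14 and comes back at 19. Step 12 is run with pent-4-enoic acid in place of acetic acid to give (1R)-4-hydroxy-10-methoxy-5,8,11-trimethyl-3,7-dioxo-1,3-dihydro-7H-isobenzofuro[4,5-b][1,4]benzodioxepin-1-yl pent-4-enoate F9. N-Iodosuccinimide in MeCN–H2O at 0 °C then triggers iodolactonization of the pentenoyl group, which releases 19 at neutral pH without an enzyme.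

**Further compounds**

F1 | step 12 | 6-(1,3-dioxolan-2-yl)-8-hydroxy-3-methoxy-1,4,9-trimethyl-11-oxo-11H-dibenzo[b,e][1,4]dioxepine-7-carbaldehyde | COc1cc(C)c2C(=O)Oc3c(C)c(O)c(C=O)c(C4OCCO4)c3Oc2c1C
F2 | step 12 | 6-(1,3-dioxolan-2-yl)-8-hydroxy-3-methoxy-1,4,9-trimethyl-11-oxo-11H-dibenzo[b,e][1,4]dioxepine-7-carboxylic acid | COc1cc(C)c2C(=O)Oc3c(C)c(O)c(C(=O)O)c(C4OCCO4)c3Oc2c1C
F3 | step 12 | racemic 1,4-dihydroxy-10-methoxy-5,8,11-trimethyl-1H-isobenzofuro[4,5-b][1,4]benzodioxepine-3,7-dione | COc1cc(C)c2c(c1C)Oc1c(c(C)c(O)c3c1C(O)OC3=O)OC2=O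
F4 | step 8 | 4,6-bis(benzyloxy)-7-bromo-5-methyl-2-benzofuran-1(3H)-one | O=C1OCc2c(OCc3ccccc3)c(C)c(OCc3ccccc3)c(Br)c12
F5 | step 8 | methyl 2-{[5,7-bis(benzyloxy)-6-methyl-3-oxo-1,3-dihydro-2-benzofuran-4-yl]oxy}-4-methoxy-3,6-dimethylbenzoate | COC(=O)c1c(C)cc(OC)c(C)c1Oc1c(OCc2ccccc2)c(C)c(OCc2ccccc2)c2COC(=O)c12
F6 | step 8 | methyl 2-[2,4-bis(benzyloxy)-5,6-bis(hydroxymethyl)-3-methylphenoxy]-4-methoxy-3,6-dimethylbenzoate | COC(=O)c1c(C)cc(OC)c(C)c1Oc1c(OCc2ccccc2)c(C)c(OCc2ccccc2)c(CO)c1CO
F7 | step 8 | methyl 2-[2,4-bis(benzyloxy)-5,6-diformyl-3-methylphenoxy]-4-methoxy-3,6-dimethylbenzoate | COC(=O)c1c(C)cc(OC)c(C)c1Oc1c(OCc2ccccc2)c(C)c(OCc2ccccc2)c(C=O)c1C=O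
F8 | step 8 | 2-[2,4-bis(benzyloxy)-5,6-diformyl-3-methylphenoxy]-4-methoxy-3,6-dimethylbenzoic acid | OC(=O)c1c(C)cc(OC)c(C)c1Oc1c(OCc2ccccc2)c(C)c(OCc2ccccc2)c(C=O)c1C=O
F9 | step 13 | (1R)-4-hydroxy-10-methoxy-5,8,11-trimethyl-3,7-dioxo-1,3-dihydro-7H-isobenzofuro[4,5-b][1,4]benzodioxepin-1-yl pent-4-enoate | COc1cc(C)c2c(c1C)Oc1c(c(C)c(O)c3c1[C@H](OC(=O)CCC=C)OC3=O)OC2=O
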